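A direct plan would keep both arenes as bought and make ring C last: a cinchona alkaloid/LiClO4-catalysed cyclocondensation of methoxyketene with the bis-benzylated ring B aldehyde would give cis-β-lactone A1, the lithium salt of phenol A2 would open A1 at its benzylic carbon, trifluoroacetic anhydride would close ring C onto ring A to give protected flavanone A3, and BCl3 would unmask the target.
Its weakest step would be the aryloxide opening of A1: SN2 attack at a benzylic carbon carrying ortho- and para-oxygen donors would have to beat acyl–oxygen attack and ionisation, so C2 would be left to chance.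
The second would be the cyclocondensation, which would ask an untested alkoxyketene to add with high cis- and enantioselectivity to a hindered, electron-rich aldehyde, with both stereocentres depending on it.
The third would be the last step, in which BCl3 would have to remove three benzyl groups and pick the 5-methyl ether out of four methyl ethers on the finished, epimerisable flavanone, the material one would least like to risk.

**Plan of the new route**
The retrosynthesis cuts, in this order, the O–CH3 and C3–O bonds at C3, then the C2–C1′ bond between ring C and ring B, and last the O1–C2 and C2–C3 bonds of a chromone and its C4–C4a bond.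
Ring A is bought, ring C is closed on it at step 2 as a flat 4H-chromen-4-one, and ring B is joined last at step 7.
The feature used is that C2 of the target is at once the β-carbon of the O1–C2=C3–C4=O unit of a chromone and the benzylic carbon of ring B, while C3 is the α-carbon of the C4 ketone.
An aryl–rhodium bond can therefore add to C2 under ligand control, and the C3 oxygen can then enter from the face away from the new aryl group.
No bond to C2 is made by substitution and no ketene cycloaddition is needed; the only methyl ether cleavage is at step 3, on an achiral chromone in which the peri carbonyl singles out O5, and the last step removes acetals only.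

Key step: step 7

Assumption: the (S)-configured biaryl bisphosphine is taken to deliver the aryl group to the chromone face that gives (2S)-12, as with simple chromones; if the first run shows the opposite sense, its mirror image is used.
Assumption: 2,6-dimethoxybenzene-1,4-diol and 3-methoxybenzene-1,2-diol are taken as bought.

Step 1
Reactants: 1 2,6-dimethoxybenzene-1,4-diol
Product: 3 1-(2,5-dihydroxy-4,6-dimethoxyphenyl)ethan-1-one, via ketiminium chloride 2 (not isolated)
Conditions: MeCN (5 equiv), ZnCl2 (0.5 equiv), HCl (g), Et2O, 0 °C; then H2O, 90 °C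
Reagents that add atoms: acetonitrile CC#N; water O
Why: Houben–Hoesch acylation, in which the nitrilium ion attacks C3, which is equivalent to C5 by symmetry and lies ortho or para to three oxygens, so that no regiochemical choice exists and hydrolysis of the ketiminium salt gives the chelated ortho-hydroxy ketone; no stereocentre.

Step 2
Reactants: 3 1-(2,5-dihydroxy-4,6-dimethoxyphenyl)ethan-1-one
Product: 5 6-hydroxy-5,7-dimethoxy-4H-chromen-4-one, via enaminone 4 (not isolated)
Conditions: Me2NCH(OMe)2 (3 equiv), toluene, 95 °C; then AcOH, 80 °C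
Reagents that add atoms: N,N-dimethylformamide dimethyl acetal COC(OC)N(C)C
Why: Enaminone condensation and cyclisation (chromone synthesis from a 2-hydroxyacetophenone), in which the acetyl methyl group condenses with the formamide acetal and the single ortho-hydroxy group adds to the enaminone and expels dimethylamine, so that ring C can close in one direction only; no stereocentre.

Step 3
Reactants: 5 6-hydroxy-5,7-dimethoxy-4H-chromen-4-one
Product: 6 5,6-dihydroxy-7-methoxy-4H-chromen-4-one
Conditions: BCl3 (2.5 equiv), CH2Cl2, −78 → 0 °C; then H2O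
Reagents that add atoms: none
Why: Chelation-controlled Lewis-acid ether cleavage, in which boron held between the C4 carbonyl oxygen and O5 (and bound to O6) cleaves the peri 5-OMe through a six-membered chelate while the 7-OMe, which has no carbonyl partner, stays; no stereocentre.

Step 4
Reactants: 6 5,6-dihydroxy-7-methoxy-4H-chromen-4-one
Product: 7 7-methoxy-5,6-bis(methoxymethoxy)-4H-chromen-4-one
Conditions: NaH (2.5 equiv), MOMCl (3 equiv), DMF, 0 °C → rt
Reagents that add atoms: chloromethyl methyl ether COCCl
Why: Williamson-type etherification (methoxymethyl protection), in which the sodium salt of the chelated 5-OH is alkylated as well as the 6-OH, and the two acetals should survive the rhodium step, the silyl triflate, the dioxirane and the oxonium salt yet leave with dilute acid at the end; no stereocentre.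

Step 5
Reactants: 8 3-methoxybenzene-1,2-diol
Product: 9 1-methoxy-2,3-bis(methoxymethoxy)benzene
Conditions: NaH (2.4 equiv), MOMCl (2.6 equiv), THF/DMF, 0 °C → rt
Reagents that add atoms: chloromethyl methyl ether COCCl
Why: Williamson-type etherification (methoxymethyl protection), which masks the catechol and at the same time places on O3 the group that directs the lithiation of the next step; no stereocentre.

Step 6
Reactants: 9 1-methoxy-2,3-bis(methoxymethoxy)benzene
Product: 11 [4-methoxy-2,3-bis(methoxymethoxy)phenyl]boronic acid, via aryllithium 10 (not isolated)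
Conditions: n-BuLi (1.2 equiv), THF, 0 °C; B(OiPr)3 (1.5 equiv), −78 °C → rt; aq. NH4Cl
Reagents that add atoms: triisopropyl borate CC(C)OB(OC(C)C)OC(C)C; water O
Why: Directed ortho-metalation and borylation, in which the methoxymethoxy group on C3, a stronger director than the methyl ether on C1, guides lithium to C4, the carbon ortho to it and para to the methoxy group, which becomes C1′ of ring B; no stereocentre.

Step 7
Reactants: 7 7-methoxy-5,6-bis(methoxymethoxy)-4H-chromen-4-one; 11 [4-methoxy-2,3-bis(methoxymethoxy)phenyl]boronic acid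
Product: 12 (2S)-7-methoxy-2-[4-methoxy-2,3-bis(methoxymethoxy)phenyl]-5,6-bis(methoxymethoxy)-2,3-dihydro-4H-chromen-4-one
Conditions: [Rh(OH)(cod)]2 (1.5 mol %), (S)-2,2′-bis[bis(3,4,5-trifluorophenyl)phosphino]-6,6′-dimethoxy-1,1′-biphenyl (3.3 mol %), 11 (2.5 equiv), toluene/H2O 10:1, 40 °C
Reagents that add atoms: none
Why: Rhodium-catalysed asymmetric 1,4-addition of an arylboronic acid to a chromone (Hayashi–Miyaura reaction), the closest known case being arylboronic acids plus chromones giving 2-arylchroman-4-ones with an electron-poor biaryl bisphosphine. Transmetalation gives an aryl complex of monovalent rhodium, which inserts the C2=C3 bond with the aryl group going to C2, the β-carbon of the O1–C2=C3–C4=O enone, and water then protonates the oxa-π-allyl rhodium enolate. The step closes no ring; it joins ring B to the preformed bicycle of rings A and C through the C2–C1′ bond. The new stereocentre C2 is set by the ligand alone, which leaves one face of the flat chromone open to the aryl–rhodium bond, so no group of the substrate has to direct. The step needs 1,4- over 1,2-addition and protonation of the enolate faster than loss of the aryloxide from it, since ring opening to the chalcone would re-close without control. The conjugated C4 carbonyl flanked by the 5-acetal should disfavour 1,2-attack, and the aqueous medium and the π-acidic phosphine should secure fast protonation.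

Step 8
Reactants: 12 (2S)-7-methoxy-2-[4-methoxy-2,3-bis(methoxymethoxy)phenyl]-5,6-bis(methoxymethoxy)-2,3-dihydro-4H-chromen-4-one
Product: 15 (2R,3R)-3-hydroxy-7-methoxy-2-[4-methoxy-2,3-bis(methoxymethoxy)phenyl]-5,6-bis(methoxymethoxy)-2,3-dihydro-4H-chromen-4-one, via enol silane 13 (not isolated), via silyloxy ketone 14 (not isolated)
Conditions: a) TBSOTf (1.5 equiv), Et3N (3 equiv), CH2Cl2, −78 → 0 °C; b) dimethyldioxirane (1.2 equiv, acetone), CH2Cl2, −40 °C; c) HF·pyridine, THF, 0 °C
Reagents that add atoms: dimethyldioxirane CC1(C)OO1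
Why: Rubottom oxidation, in which soft enolisation gives the 4-silyloxy-2H-chromene without ring opening and the dioxirane epoxidises C3=C4 from the face away from the C2 aryl group, so that after silyl migration the C3–O bond is trans to the aryl group and C3 is (R) by substrate control, while C2 is untouched and changes its descriptor to (R) only through the new priority of C3.

Step 9
Reactants: 15 (2R,3R)-3-hydroxy-7-methoxy-2-[4-methoxy-2,3-bis(methoxymethoxy)phenyl]-5,6-bis(methoxymethoxy)-2,3-dihydro-4H-chromen-4-one
Product: 16 (2R,3R)-3,7-dimethoxy-2-[4-methoxy-2,3-bis(methoxymethoxy)phenyl]-5,6-bis(methoxymethoxy)-2,3-dihydro-4H-chromen-4-one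
Conditions: Me3OBF4 (4 equiv), 1,8-bis(dimethylamino)naphthalene (4 equiv), 4 Å MS, CH2Cl2, 0 °C → rt
Reagents that add atoms: trimethyloxonium tetrafluoroborate C[O+](C)C.F[B-](F)(F)F
Why: O-Methylation with an oxonium salt and a non-nucleophilic amine, in which the neutral alcohol attacks the oxonium ion and no alkoxide or enolate is formed, so that neither ring opening at C2 nor epimerisation at C3 can start and both stereocentres are kept.

Step 10
Reactants: 16 (2R,3R)-3,7-dimethoxy-2-[4-methoxy-2,3-bis(methoxymethoxy)phenyl]-5,6-bis(methoxymethoxy)-2,3-dihydro-4H-chromen-4-one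
Product: 17 (2R,3R)-2-(2,3-dihydroxy-4-methoxyphenyl)-5,6-dihydroxy-3,7-dimethoxy-2,3-dihydro-4H-chromen-4-one (target)
Conditions: HCl (2 M in MeOH), THF, 0 → 20 °C
Reagents that add atoms: none
Why: Acid-catalysed acetal exchange (methoxymethyl ether cleavage), in which the four methoxymethyl groups pass to methanol as dimethoxymethane under conditions that touch none of the three methyl ethers and form no base, so that C2 and C3 should stay (2R,3R).

**Compound list**
1 | 2,6-dimethoxybenzene-1,4-diol | COc1cc(O)cc(OC)c1O | starting material
2 | 1-(2,5-dihydroxy-4,6-dimethoxyphenyl)ethan-1-iminium chloride | CC(=[NH2+])c1c(O)cc(OC)c(O)c1OC.[Cl-] | intermediate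
3 | 1-(2,5-dihydroxy-4,6-dimethoxyphenyl)ethan-1-one | CC(=O)c1c(O)cc(OC)c(O)c1OC | intermediate
4 | (E)-1-(2,5-dihydroxy-4,6-dimethoxyphenyl)-3-(dimethylamino)prop-2-en-1-one | CN(C)/C=C/C(=O)c1c(O)cc(OC)c(O)c1OC | intermediate
5 | 6-hydroxy-5,7-dimethoxy-4H-chromen-4-one | COc1cc2occc(=O)c2c(OC)c1O | intermediate
6 | 5,6-dihydroxy-7-methoxy-4H-chromen-4-one | COc1cc2occc(=O)c2c(O)c1O | intermediate
7 | 7-methoxy-5,6-bis(methoxymethoxy)-4H-chromen-4-one | COCOc1c(OC)cc2occc(=O)c2c1OCOC | intermediate
8 | 3-methoxybenzene-1,2-diol | COc1cccc(O)c1O | starting material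
9 | 1-methoxy-2,3-bis(methoxymethoxy)benzene | COCOc1cccc(OC)c1OCOC | intermediate
10 | [4-methoxy-2,3-bis(methoxymethoxy)phenyl]lithium | [Li]c1ccc(OC)c(OCOC)c1OCOC | intermediate
11 | [4-methoxy-2,3-bis(methoxymethoxy)phenyl]boronic acid | OB(O)c1ccc(OC)c(OCOC)c1OCOC | intermediate
12 | (2S)-7-methoxy-2-[4-methoxy-2,3-bis(methoxymethoxy)phenyl]-5,6-bis(methoxymethoxy)-2,3-dihydro-4H-chromen-4-one | COc1ccc([C@H]2Oc3cc(OC)c(OCOC)c(OCOC)c3C(=O)C2)c(OCOC)c1OCOC | intermediate
13 | (2S)-4-[(tert-butyldimethylsilyl)oxy]-7-methoxy-2-[4-methoxy-2,3-bis(methoxymethoxy)phenyl]-5,6-bis(methoxymethoxy)-2H-chromene | COc1ccc([C@H]2Oc3cc(OC)c(OCOC)c(OCOC)c3C(O[Si](C)(C)C(C)(C)C)=C2)c(OCOC)c1OCOC | intermediate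
14 | (2R,3R)-3-[(tert-butyldimethylsilyl)oxy]-7-methoxy-2-[4-methoxy-2,3-bis(methoxymethoxy)phenyl]-5,6-bis(methoxymethoxy)-2,3-dihydro-4H-chromen-4-one (2,3-trans) | COc1ccc([C@H]2Oc3cc(OC)c(OCOC)c(OCOC)c3C(=O)[C@@H]2O[Si](C)(C)C(C)(C)C)c(OCOC)c1OCOC | intermediate
15 | (2R,3R)-3-hydroxy-7-methoxy-2-[4-methoxy-2,3-bis(methoxymethoxy)phenyl]-5,6-bis(methoxymethoxy)-2,3-dihydro-4H-chromen-4-one | COc1ccc([C@H]2Oc3cc(OC)c(OCOC)c(OCOC)c3C(=O)[C@@H]2O)c(OCOC)c1OCOC | intermediate
16 | (2R,3R)-3,7-dimethoxy-2-[4-methoxy-2,3-bis(methoxymethoxy)phenyl]-5,6-bis(methoxymethoxy)-2,3-dihydro-4H-chromen-4-one | COc1ccc([C@H]2Oc3cc(OC)c(OCOC)c(OCOC)c3C(=O)[C@@H]2OC)c(OCOC)c1OCOC | intermediate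
17 | (2R,3R)-2-(2,3-dihydroxy-4-methoxyphenyl)-5,6-dihydroxy-3,7-dimethoxy-2,3-dihydro-4H-chromen-4-one | COc1ccc([C@H]2Oc3cc(OC)c(O)c(O)c3C(=O)[C@@H]2OC)c(O)c1O | target

Total step count: 10. Longest linear sequence: 8 steps (steps 1, 2, 3, 4, 7, 8, 9 and 10).

**Steps most likely to fail**

Step 7. The hindered, electron-rich boronic acid may transmetalate slowly and lose boron to water, and the rhodium enolate may lose the aryloxide, so that ring opening and re-closure erode the enantiomeric purity. The fallback sets out from 7 and 11 and gives up asymmetric induction for a resolution. A cationic aryl complex of divalent palladium (Pd(OCOCF3)2, 2,2′-bipyridine, NH4PF6, H2O, ClCH2CH2Cl, 60 °C), whose carbon-bound enolate is protonated directly, would give racemic 7-methoxy-2-[4-methoxy-2,3-bis(methoxymethoxy)phenyl]-5,6-bis(methoxymethoxy)-2,3-dihydro-4H-chromen-4-one F1. Kinetic resolution by asymmetric transfer hydrogenation (RuCl(p-cymene)(TsDPEN) in the configuration that reduces the (2R)-ketone, HCO2H/Et3N, stopped near half conversion) would turn the unwanted enantiomer into (2R,4R)-7-methoxy-2-[4-methoxy-2,3-bis(methoxymethoxy)phenyl]-5,6-bis(methoxymethoxy)-3,4-dihydro-2H-chromen-4-ol F2 and leave the (2S)-ketone. The fallback comes back to the route at 12.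

Step 9. Alkylation of the hindered, hydrogen-bonded C3 hydroxy group may be slow, and the oxonium salt may attack the acetal oxygens and scramble the methoxymethyl groups. The fallback sets out from 15 and replaces the oxonium electrophile by silver-assisted alkylation (MeI, Ag2O, 4 Å MS, CH2Cl2, 40 °C). This is the classical etherification of α-hydroxy carbonyl compounds, in which iodide is pulled off by silver and no free alkoxide is formed. It makes no new compound (F0) and comes back to the route at 16.

Step 8. The silyl triflate may clip an acetal, and the dioxirane may over-oxidise the electron-rich rings or attack the enol silane with poor facial selectivity. The fallback sets out from 12 and oxidises the metal enolate instead of the enol silane. NaN(SiMe3)2 in THF at −78 °C would give sodium (2S)-7-methoxy-2-[4-methoxy-2,3-bis(methoxymethoxy)phenyl]-5,6-bis(methoxymethoxy)-2H-chromen-4-olate F3, which would be hydroxylated by 2-(phenylsulfonyl)-3-phenyloxaziridine, again from the face away from the aryl group, and quenched with AcOH at −78 °C. The fallback comes back to the route at 15.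

**Further compounds**
F1 | step 7 | rac-7-methoxy-2-[4-methoxy-2,3-bis(methoxymethoxy)phenyl]-5,6-bis(methoxymethoxy)-2,3-dihydro-4H-chromen-4-one | COc1ccc(C2Oc3cc(OC)c(OCOC)c(OCOC)c3C(=O)C2)c(OCOC)c1OCOC
F2 | step 7 | (2R,4R)-7-methoxy-2-[4-methoxy-2,3-bis(methoxymethoxy)phenyl]-5,6-bis(methoxymethoxy)-3,4-dihydro-2H-chromen-4-ol | COc1ccc([C@@H]2Oc3cc(OC)c(OCOC)c(OCOC)c3[C@H](O)C2)c(OCOC)c1OCOC
F0 | step 9 | none | none
F3 | step 8 | sodium (2S)-7-methoxy-2-[4-methoxy-2,3-bis(methoxymethoxy)phenyl]-5,6-bis(methoxymethoxy)-2H-chromen-4-olate | [Na+].COc1ccc([C@H]2Oc3cc(OC)c(OCOC)c(OCOC)c3C([O-])=C2)c(OCOC)c1OCOC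
A1 | direct plan | (3R,4S)-4-[2,3-bis(benzyloxy)-4-methoxyphenyl]-3-methoxyoxetan-2-one | COc1ccc([C@@H]2OC(=O)[C@@H]2OC)c(OCc2ccccc2)c1OCc1ccccc1
A2 | direct plan | 4-(benzyloxy)-3,5-dimethoxyphenol | COc1cc(O)cc(OC)c1OCc1ccccc1
A3 | direct plan | (2R,3R)-6-(benzyloxy)-2-[2,3-bis(benzyloxy)-4-methoxyphenyl]-3,5,7-trimethoxy-2,3-dihydro-4H-chromen-4-one | COc1ccc([C@H]2Oc3cc(OC)c(OCc4ccccc4)c(OC)c3C(=O)[C@@H]2OC)c(OCc2ccccc2)c1OCc1ccccc1
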